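**Plan**

1. Retrosynthesis: the C2 oxygen is removed first (β-diketone enol → enone 21 → ketone 19). Then C1–C9 and C1–C2 are cut together, which contracts the ring C1–C2–C3–C4–C5–C9 to a cyclopentane-1,3-dione and opens the carbocycle. Then C5–prenyl, C5–C6, C10–isopropyl and C7–C8 are cut, back to geraniol, 5-methylhex-4-enoic acid and cyclopentane-1,3-dione.
2. Forward: the open chain C6–C7–C8–C1 is made first (C7–C8 by Ireland–Claisen rearrangement). Its vinyl end becomes the α-diazo isopropyl ketone (C1, C10), and its other end (C6) is joined to a 2-prenylcyclopentane-1,3-dione (ring C5–C9–C2–C3–C4).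
3. Key event: the diazo carbon C1 adds to one ring carbonyl (C9) and closes the carbocycle C1–C8–C7–C6–C5–C9. Loss of N2 then moves C2 from C9 to C1, so the five-membered dione ring grows by one atom into the ring C1–C2–C3–C4–C5–C9 and the bicyclo[3.3.1]nonane core appears in one operation.
4. Enabling feature: C1 carries an acyl group and lies between the bridging carbonyl C9 and C2, so an α-diazo ketone carbon can act first as nucleophile and then as migration terminus. C5 lies between two carbonyl carbons (C9, C4), so a symmetric 2,2-disubstituted cyclopentane-1,3-dione is its natural precursor.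
5. Stereochemistry: C7 and C8 come from the chair Ireland–Claisen transition state under a C2-symmetric boron controller. C5 and C1 are set in the key step by the choice between the two diastereotopic ring carbonyls (C7 prenyl equatorial) and by the bridge.
6. Endgame: Saegusa–Ito desaturation, nucleophilic epoxidation and epoxy ketone → 1,3-diketone isomerisation.

Key step: step 12

**Remarks**

- Numbering used throughout (also for open-chain precursors): C1 acyl-bearing bridgehead, C2–C3–C4 three-carbon bridge (C2 next to C1), C5 prenyl-bearing bridgehead, C6 CH2, C7 CH(prenyl), C8 C(CH3)(homoprenyl), C9 bridging carbonyl, C10 isobutyryl carbonyl.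
- Assumption: the (R,R)-configured boron controller is taken to select the enolate face that leads to (2R,3S)-4; if the sense is opposite, its mirror image is used.
- Assumption: the 1,3-diketone formed in step 15 equilibrates to the enol tautomer drawn for the target.

**Route**

Step 1
Reactants: 1 geraniol; 2 5-methylhex-4-enoic acid
Product: 3 geranyl 5-methylhex-4-enoate
Conditions: DCC, DMAP (cat.), CH2Cl2, 0 °C → rt
Reagents that add atoms: none
Why: Steglich esterification of a primary allylic alcohol with an unhindered acid leaves the three trisubstituted alkenes untouched; no stereocentre is formed.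

Step 2
Reactants: 3 geranyl 5-methylhex-4-enoate
Product: 4 (2R,3S)-3-ethenyl-3,7-dimethyl-2-(3-methylbut-2-en-1-yl)oct-6-enoic acid
Conditions: (4R,5R)-2-bromo-4,5-diphenyl-1,3-bis(4-methylbenzenesulfonyl)-1,3,2-diazaborolidine, i-Pr2NEt, CH2Cl2, −78 °C (Z(O)-boron enolate: α-substituent cis to O–B), then −20 °C; aqueous work-up
Reagents that add atoms: none
Why: Enantioselective Ireland–Claisen rearrangement of the Z(O)-boron enolate through a chair transition state with the (E)-alkene (prenyl pseudo-equatorial, geranyl methyl pseudo-axial) forms C7–C8 and sets the relative configuration of C7 and the quaternary C8, while the sulfonamide ligand on boron selects the enolate face and hence the absolute configuration.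

Step 3
Reactants: 4 (2R,3S)-acid
Product: 5 (2R,3S)-3-ethenyl-3,7-dimethyl-2-(3-methylbut-2-en-1-yl)oct-6-en-1-ol
Conditions: LiAlH4, Et2O, 0 °C → rt
Reagents that add atoms: none
Why: Hydride reduction of the acid to the primary alcohol (C6) does not touch isolated alkenes or the two stereocentres.

Step 4
Reactants: 5 alcohol
Product: 6 tert-butyl{[(2R,3S)-3-ethenyl-3,7-dimethyl-2-(3-methylbut-2-en-1-yl)oct-6-en-1-yl]oxy}dimethylsilane
Conditions: TBSCl, imidazole, DMF, rt
Reagents that add atoms: tert-butyldimethylsilyl chloride, CC(C)(C)[Si](C)(C)Cl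
Why: Silylation masks the C6 hydroxyl, which would otherwise cyclise onto the alkene in the next step and would quench the later organometallic and amide bases.

Step 5
Reactants: 6 silyl ether
Product: 7 (3S)-3-[(2R)-1-(tert-butyldimethylsilyloxy)-5-methylhex-4-en-2-yl]-3,7-dimethyloct-6-enal
Conditions: PdCl2(PhCN)2 (cat.), CuCl2·2H2O (cat.), AgNO2 (cat.), O2 (1 atm), t-BuOH/MeNO2, rt
Reagents that add atoms: dioxygen, O=O
Why: Nitrite-modified, aldehyde-selective Wacker oxidation oxidises only the monosubstituted alkene at its terminal carbon (the neighbouring quaternary C8 further disfavours internal attack); the trisubstituted alkenes and the silyl ether are inert.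

Step 6
Reactants: 7 aldehyde
Product: 9 (5S)-5-[(2R)-1-(tert-butyldimethylsilyloxy)-5-methylhex-4-en-2-yl]-2,5,9-trimethyldec-8-en-3-one, via chloromagnesium alkoxide 8 (not isolated)
Conditions: i-PrMgCl, THF, −78 → 0 °C; then 1,1'-(azodicarbonyl)dipiperidine, 0 °C → rt
Reagents that add atoms: isopropylmagnesium chloride, CC(C)[Mg]Cl
Why: Grignard addition to the unhindered aldehyde followed by Oppenauer-type hydride transfer from the magnesium alkoxide to the azodicarboxamide gives the isopropyl ketone in one flask, so the transient carbinol centre (both epimers) is removed at once.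

Step 7
Reactants: 9 ketone
Product: 11 (5R)-5-[(2R)-1-(tert-butyldimethylsilyloxy)-5-methylhex-4-en-2-yl]-4-diazo-2,5,9-trimethyldec-8-en-3-one, via trifluoroacetyl ketone 10 (not isolated)
Conditions: LiN(SiMe3)2, THF, −78 °C; CF3CO2CH2CF3; then 4-acetamidobenzenesulfonyl azide, Et3N, H2O, MeCN, rt
Reagents that add atoms: 4-acetamidobenzenesulfonyl azide, CC(=O)Nc1ccc(cc1)S(=O)(=O)N=[N+]=[N-]
Why: Detrifluoroacetylative diazo transfer: only the 1,3-diketone formed at the α-methylene C1 can still be deprotonated for transfer (acylation at the isopropyl methine gives a non-enolisable product that reverts on work-up), so the diazo group enters next to the quaternary C8; no stereocentre is touched.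

Step 8
Reactants: 11 diazo ketone silyl ether
Product: 12 (5R)-4-diazo-5-[(2R)-1-hydroxy-5-methylhex-4-en-2-yl]-2,5,9-trimethyldec-8-en-3-one
Conditions: Bu4NF, THF, 0 °C → rt
Reagents that add atoms: none
Why: Fluoride cleaves the primary silyl ether under non-acidic conditions, which a fully substituted α-diazo ketone tolerates.

Step 9
Reactants: 12 diazo alcohol
Product: 13 (2R,3R)-3-(1-diazo-3-methyl-2-oxobutyl)-3,7-dimethyl-2-(3-methylbut-2-en-1-yl)oct-6-enal
Conditions: Dess–Martin periodinane, NaHCO3, CH2Cl2, 0 °C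
Reagents that add atoms: none
Why: Buffered Dess–Martin oxidation gives the α-branched aldehyde (C6) without epimerising C7 and without attacking the diazo group or the alkenes.

Step 10
Reactants: 13 diazo keto aldehyde; 14 cyclopentane-1,3-dione
Product: 16 2-[(2S,3R)-3-(1-diazo-3-methyl-2-oxobutyl)-3,7-dimethyl-2-(3-methylbut-2-en-1-yl)oct-6-en-1-yl]cyclopentane-1,3-dione, via alkylidene dione 15 (not isolated)
Conditions: diethyl 2,6-dimethyl-1,4-dihydropyridine-3,5-dicarboxylate (Hantzsch ester), L-proline (cat.), CH2Cl2, rt; product used directly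
Reagents that add atoms: none
Why: Organocatalytic reductive alkylation (Knoevenagel condensation, then conjugate hydride transfer from the Hantzsch ester) C-alkylates the cyclic 1,3-dione under near-neutral conditions that spare the diazo ketone; C7 is not touched because the hindered α-branched aldehyde forms an enamine only slowly.

Step 11
Reactants: 16 diazo dione
Product: 17 2-[(2S,3R)-3-(1-diazo-3-methyl-2-oxobutyl)-3,7-dimethyl-2-(3-methylbut-2-en-1-yl)oct-6-en-1-yl]-2-(3-methylbut-2-en-1-yl)cyclopentane-1,3-dione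
Conditions: prenyl bromide, K2CO3, acetone, rt
Reagents that add atoms: 1-bromo-3-methylbut-2-ene, CC(C)=CCBr
Why: C-Alkylation of the 2-alkyl-1,3-dione enolate with a reactive allylic bromide makes C5 quaternary (not yet stereogenic, its two carbonyl arms being identical) and turns both ring carbonyls into non-enolised, electrophilic ketones.

Step 12
Reactants: 17 diazo dione
Product: 19 (1R,5R,7S,8R)-8-methyl-8-(4-methylpent-3-en-1-yl)-5,7-bis(3-methylbut-2-en-1-yl)-1-(2-methylpropanoyl)bicyclo[3.3.1]nonane-4,9-dione, via diazonium alkoxide 18 (not isolated)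
Conditions: Sc(OTf)3 (20 mol %), 4 Å molecular sieves, CH2Cl2, −40 °C → rt
Reagents that add atoms: none
Why: Proposed new method: Sc(OTf)3 bridges one ring carbonyl and the isobutyryl oxygen, the diazo carbon C1 adds to that carbonyl carbon C9 (6-exo-trig closure of the carbocycle C1–C8–C7–C6–C5–C9) to give diazonium alkoxide 18, and loss of N2 with 1,2-shift of the ring methylene C2 from C9 to C1 expands the ring C5–C9–C2–C3–C4 to C1–C2–C3–C4–C5–C9 while C9 returns to a ketone. The closest known reaction types are the Lewis-acid-catalysed diazo–carbonyl homologation of cyclic ketones with α-alkyl-α-diazo carbonyl compounds (Tiffeneau–Demjanov or Büchner–Curtius–Schlotterbeck type) and the semipinacol ring expansion of ring-fusion carbinols of cis-fused hydrindanediones to bicyclo[3.3.1]nonanes. The second ring is therefore closed by migration, a fused bicycle becoming a bridged one. C5 is set by which of the two diastereotopic carbonyls is attacked: attack perpendicular to the dione plane forces C4 axial on C5, and the chair with the C7 prenyl equatorial (C8 methyl axial) is the only one free of a 1,3-diaxial prenyl/C4 clash; C1 is set by the shift with inversion at C1 and is in any case fixed by the bridge. Selectivity needed: attack by C1 and not Prins attack by the prenyl alkenes (the diazo carbon is by far the better nucleophile), and migration of C2 and not of the ring-fusion carbon C5 or oxirane closure. This is secured by the scandium chelate between the C9 and C10 oxygens, which holds N2+ antiperiplanar to C2 and ties up the alkoxide, by the low migratory aptitude of the acyl-bearing quaternary C5, and by reversible addition that returns unproductive adducts.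

Step 13
Reactants: 19 bicyclic diketone
Product: 21 (1R,5R,7S,8R)-8-methyl-8-(4-methylpent-3-en-1-yl)-5,7-bis(3-methylbut-2-en-1-yl)-1-(2-methylpropanoyl)bicyclo[3.3.1]non-2-ene-4,9-dione, via trimethylsilyl enol ether 20 (not isolated)
Conditions: LiN(SiMe3)2, Me3SiCl, THF, −78 °C; then Pd(OAc)2 (1 equiv), MeCN, rt
Reagents that add atoms: none
Why: Saegusa–Ito oxidation: kinetic deprotonation takes place at the only ring α-methylene (C3; C9 has no α-hydrogen and the isopropyl methine is slower), and Pd(OAc)2 converts the silyl enol ether into the C2=C3 enone without touching the configured centres.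

Step 14
Reactants: 21 enone
Product: 22 2,3-epoxide of 21, oxirane oxygen syn to the C9 bridge, C1, C5, C7 and C8 as in 21
Conditions: t-BuOOH, DBU, CH2Cl2, 0 °C → rt
Reagents that add atoms: tert-butyl hydroperoxide, CC(C)(C)OO
Why: Weitz–Scheffer nucleophilic epoxidation acts only on the electron-poor enone (the trisubstituted alkenes are untouched); the peroxide adds to C2 from the convex face syn to C9, which sets C2 and C3 (both are erased in step 15).

Step 15
Reactants: 22 epoxy ketone
Product: 23 (1R,5R,7S,8R)-4-hydroxy-8-methyl-8-(4-methylpent-3-en-1-yl)-5,7-bis(3-methylbut-2-en-1-yl)-1-(2-methylpropanoyl)bicyclo[3.3.1]non-3-ene-2,9-dione (target)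
Conditions: Pd(PPh3)4 (cat.), 1,2-bis(diphenylphosphino)ethane (cat.), toluene, 80 °C
Reagents that add atoms: none
Why: Palladium-catalysed isomerisation of an α,β-epoxy ketone (opening at the Cα–O bond, β-hydride elimination from C2–H) gives the 1,3-diketone, which enolises to the target; C1, C5, C7 and C8 are not involved.

**Compound list**

1 | geraniol | CC(C)=CCC/C(C)=C/CO | starting material
2 | 5-methylhex-4-enoic acid | CC(C)=CCCC(=O)O | starting material
3 | geranyl 5-methylhex-4-enoate | CC(C)=CCC/C(C)=C/COC(=O)CCC=C(C)C | intermediate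
4 | (2R,3S)-3-ethenyl-3,7-dimethyl-2-(3-methylbut-2-en-1-yl)oct-6-enoic acid | CC(C)=CCC[C@](C=C)(C)[C@@H](CC=C(C)C)C(=O)O | intermediate
5 | (2R,3S)-3-ethenyl-3,7-dimethyl-2-(3-methylbut-2-en-1-yl)oct-6-en-1-ol | CC(C)=CCC[C@](C=C)(C)[C@@H](CC=C(C)C)CO | intermediate
6 | tert-butyldimethylsilyl ether of 5 | CC(C)=CCC[C@](C=C)(C)[C@@H](CC=C(C)C)CO[Si](C)(C)C(C)(C)C | intermediate
7 | (3S)-3-[(2R)-1-(tert-butyldimethylsilyloxy)-5-methylhex-4-en-2-yl]-3,7-dimethyloct-6-enal | CC(C)=CCC[C@](CC=O)(C)[C@@H](CC=C(C)C)CO[Si](C)(C)C(C)(C)C | intermediate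
8 | chloromagnesium alkoxide of the isopropyl carbinol from 7 (both carbinol epimers) | CC(C)=CCC[C@](CC(O[Mg]Cl)C(C)C)(C)[C@@H](CC=C(C)C)CO[Si](C)(C)C(C)(C)C | intermediate
9 | (5S)-5-[(2R)-1-(tert-butyldimethylsilyloxy)-5-methylhex-4-en-2-yl]-2,5,9-trimethyldec-8-en-3-one | CC(C)=CCC[C@](CC(=O)C(C)C)(C)[C@@H](CC=C(C)C)CO[Si](C)(C)C(C)(C)C | intermediate
10 | 4-(trifluoroacetyl) derivative of 9 (1,3-diketone at C1) | CC(C)=CCC[C@](C(C(=O)C(F)(F)F)C(=O)C(C)C)(C)[C@@H](CC=C(C)C)CO[Si](C)(C)C(C)(C)C | intermediate
11 | (5R)-5-[(2R)-1-(tert-butyldimethylsilyloxy)-5-methylhex-4-en-2-yl]-4-diazo-2,5,9-trimethyldec-8-en-3-one | CC(C)=CCC[C@](C(=[N+]=[N-])C(=O)C(C)C)(C)[C@@H](CC=C(C)C)CO[Si](C)(C)C(C)(C)C | intermediate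
12 | (5R)-4-diazo-5-[(2R)-1-hydroxy-5-methylhex-4-en-2-yl]-2,5,9-trimethyldec-8-en-3-one | CC(C)=CCC[C@](C(=[N+]=[N-])C(=O)C(C)C)(C)[C@@H](CC=C(C)C)CO | intermediate
13 | (2R,3R)-3-(1-diazo-3-methyl-2-oxobutyl)-3,7-dimethyl-2-(3-methylbut-2-en-1-yl)oct-6-enal | CC(C)=CCC[C@](C(=[N+]=[N-])C(=O)C(C)C)(C)[C@@H](CC=C(C)C)C=O | intermediate
14 | cyclopentane-1,3-dione | O=C1CCC(=O)C1 | starting material
15 | 2-alkylidenecyclopentane-1,3-dione from 13 and 14 | CC(C)=CCC[C@](C(=[N+]=[N-])C(=O)C(C)C)(C)[C@@H](CC=C(C)C)C=C1C(=O)CCC1=O | intermediate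
16 | 2-[(2S,3R)-3-(1-diazo-3-methyl-2-oxobutyl)-3,7-dimethyl-2-(3-methylbut-2-en-1-yl)oct-6-en-1-yl]cyclopentane-1,3-dione | CC(C)=CCC[C@](C(=[N+]=[N-])C(=O)C(C)C)(C)[C@@H](CC=C(C)C)CC1C(=O)CCC1=O | intermediate
17 | 2-[(2S,3R)-3-(1-diazo-3-methyl-2-oxobutyl)-3,7-dimethyl-2-(3-methylbut-2-en-1-yl)oct-6-en-1-yl]-2-(3-methylbut-2-en-1-yl)cyclopentane-1,3-dione | CC(C)=CCC[C@](C(=[N+]=[N-])C(=O)C(C)C)(C)[C@@H](CC=C(C)C)CC1(CC=C(C)C)C(=O)CCC1=O | intermediate
18 | cis-fused diazonium alkoxide (alkoxide at ring-fusion C9, diazonium at C1 on the alkoxide face, C2 still on C9) | CC(C)=CCC[C@]1(C)[C@@H](CC=C(C)C)C[C@]2(CC=C(C)C)C(=O)CC[C@]2([O-])[C@]1([N+]#N)C(=O)C(C)C | intermediate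
19 | (1R,5R,7S,8R)-8-methyl-8-(4-methylpent-3-en-1-yl)-5,7-bis(3-methylbut-2-en-1-yl)-1-(2-methylpropanoyl)bicyclo[3.3.1]nonane-4,9-dione | CC(C)=CCC[C@]1(C)[C@@H](CC=C(C)C)C[C@@]2(CC=C(C)C)C(=O)[C@]1(C(=O)C(C)C)CCC2=O | intermediate
20 | C4 trimethylsilyl enol ether of 19 (C3=C4) | CC(C)=CCC[C@]1(C)[C@@H](CC=C(C)C)C[C@@]2(CC=C(C)C)C(=O)[C@]1(C(=O)C(C)C)CC=C2O[Si](C)(C)C | intermediate
21 | (1R,5R,7S,8R)-8-methyl-8-(4-methylpent-3-en-1-yl)-5,7-bis(3-methylbut-2-en-1-yl)-1-(2-methylpropanoyl)bicyclo[3.3.1]non-2-ene-4,9-dione | CC(C)=CCC[C@]1(C)[C@@H](CC=C(C)C)C[C@@]2(CC=C(C)C)C(=O)[C@]1(C(=O)C(C)C)C=CC2=O | intermediate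
22 | 2,3-epoxide of 21, oxirane oxygen syn to C9 | CC(C)=CCC[C@]1(C)[C@@H](CC=C(C)C)C[C@@]2(CC=C(C)C)C(=O)[C@]1(C(=O)C(C)C)[C@@H]3O[C@@H]3C2=O | intermediate
23 | (1R,5R,7S,8R)-4-hydroxy-8-methyl-8-(4-methylpent-3-en-1-yl)-5,7-bis(3-methylbut-2-en-1-yl)-1-(2-methylpropanoyl)bicyclo[3.3.1]non-3-ene-2,9-dione | CC(C)=CCC[C@]1(C)[C@@H](CC=C(C)C)C[C@@]2(CC=C(C)C)C(=O)[C@]1(C(=O)C(C)C)C(=O)C=C2O | target

**Count**

Total steps: 15. Longest linear sequence: 15 steps (from geraniol).

**Steps most likely to fail, with fallbacks**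

Step 12 (proposed new method). What may go wrong: the diazonium alkoxide may collapse by oxirane closure or by migration of the ring-fusion carbon C5 instead of C2, or nitrogen may be lost by protonation before the C1–C9 bond forms. The fallback sets out from 17 and splits the event into known reactions. Rh2(OAc)4-catalysed S–H insertion of thiophenol into the diazo ketone gives the α-phenylsulfanyl ketone F1. Catalytic t-BuOK in THF then closes the carbocycle by intramolecular aldol addition of the now selectively acidic C1–H to a ring carbonyl, through the same chair as in step 12, giving the ring-fusion β-hydroxy sulfide F2. S-Methylation (MeOTf, 2,6-di-tert-butylpyridine, CH2Cl2) and warming trigger the sulfonium-driven semipinacol shift of C2 from C9 to C1 (ring expansion of β-hydroxy sulfides), which returns to the route at 19.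

Step 7. What may go wrong: deprotonation at the isopropyl methine, or at neither α-position of the hindered ketone, so that C-acylation and hence diazo transfer stall. The fallback sets out from 9. Reversible Claisen formylation (NaH, ethyl formate, THF) stores only the C1-formylated ketone as its enolate and gives the hydroxymethylene ketone F3. Deformylative Regitz diazo transfer (4-acetamidobenzenesulfonyl azide, Et3N, MeCN) then returns to the route at 11.

Step 14. What may go wrong: retro-Claisen cleavage at the non-enolisable tricarbonyl centre C1 by the peroxide anion, and slow conjugate addition at the neopentyl β-carbon C2. The fallback sets out from 21 and bypasses 22. Copper-catalysed conjugate borylation (B2pin2, CuCl, NaOt-Bu, Xantphos, MeOH, THF) gives the β-boryl ketone F4. Oxidation with NaBO3·4H2O gives the β-hydroxy ketone F5, and Dess–Martin oxidation of F5 gives the 1,3-diketone, which returns to the route at 23.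

**Further compounds**

F1 | step 12 | 2-{(2S)-3,7-dimethyl-3-[3-methyl-2-oxo-1-(phenylsulfanyl)butyl]-2-(3-methylbut-2-en-1-yl)oct-6-en-1-yl}-2-(3-methylbut-2-en-1-yl)cyclopentane-1,3-dione (C7, C8 as in 17; both epimers at the sulfur-bearing carbon) | CC(C)=CCC[C@](C(Sc1ccccc1)C(=O)C(C)C)(C)[C@@H](CC=C(C)C)CC1(CC=C(C)C)C(=O)CCC1=O
F2 | step 12 | cis-fused ring-fusion β-hydroxy sulfide (hydroxyl at C9, phenylsulfanyl at C1 on the hydroxyl face, C2 still on C9) | CC(C)=CCC[C@]1(C)[C@@H](CC=C(C)C)C[C@]2(CC=C(C)C)C(=O)CC[C@]2(O)[C@]1(Sc1ccccc1)C(=O)C(C)C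
F3 | step 7 | 4-(hydroxymethylene) derivative of 9 (C1-formyl ketone, enol form) | CC(C)=CCC[C@](C(=CO)C(=O)C(C)C)(C)[C@@H](CC=C(C)C)CO[Si](C)(C)C(C)(C)C
F4 | step 14 | 2-(pinacolatoboryl) derivative of 19 (boron at C2, syn to C9) | CC(C)=CCC[C@]1(C)[C@@H](CC=C(C)C)C[C@@]2(CC=C(C)C)C(=O)[C@]1(C(=O)C(C)C)[C@H](B3OC(C)(C)C(C)(C)O3)CC2=O
F5 | step 14 | 2-hydroxy derivative of 19 (hydroxyl at C2, syn to C9) | CC(C)=CCC[C@]1(C)[C@@H](CC=C(C)C)C[C@@]2(CC=C(C)C)C(=O)[C@]1(C(=O)C(C)C)[C@H](O)CC2=O
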